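**Strategy.** The 14-membered carbocycle is opened at its C10–C11 ethano link (cembrane numbering: C1 ring-fusion carbon, C14 lactone CH–O, C13 CH–OAc, C12 CH–CH3, C3/C4 epoxide, C7=C8 olefin). Both carbons arise naturally as vinyl termini: C11 from the crotylation that sets C12/C13, C10 from a vinyl group coupled to C9. Ring-closing metathesis of an acyclic diene already holding the cis-fused α-methylene lactone, the epoxide and all six stereocentres closes the macrocycle in one operation. The new C10=C11 olefin, the only disubstituted ring alkene, is then saturated by diimide while trisubstituted C7=C8 survives. The diene comes from an indium Barbier union of two fragments.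

Key step: step 12

Remark: the commercial aqueous solution of 2,2-dimethoxyacetaldehyde is assumed to be dehydrated (extraction, distillation) before use in step 9.

Notation: C15, C16 and C17 are the lactone α-carbon, the lactone carbonyl and the exocyclic methylene. Ox = (2R,3R)-3-methyl-3-[(3E)-4-methylhepta-3,6-dien-1-yl]oxiran-2-yl, attached through its CH carbon; it carries C3/C4 and C5–C10 of the target.

**Route**

Step 1
Reactants: 1 geranyl acetate
Product: 2 (2E,6E)-8-hydroxy-3,7-dimethylocta-2,6-dien-1-yl acetate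
Conditions: SeO2 (0.3 equiv), t-BuOOH, salicylic acid (cat.), CH2Cl2, 25 °C
Reagents that add atoms: tert-butyl hydroperoxide, CC(C)(C)OO
Why: The SeO2/t-BuOOH allylic oxidation (ene reaction then [2,3]-sigmatropic shift on selenium) attacks the (E)-methyl group of the electron-rich terminal olefin because the other olefin is deactivated by its allylic acetate, so the E-allylic alcohol at the future C9 is expected.

Step 2
Reactants: 2 (2E,6E)-8-hydroxy-3,7-dimethylocta-2,6-dien-1-yl acetate
Product: 3 (2E,6E)-8-bromo-3,7-dimethylocta-2,6-dien-1-yl acetate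
Conditions: CBr4, PPh3, CH2Cl2, 0 °C
Reagents that add atoms: carbon tetrabromide, BrC(Br)(Br)Br
Why: The Appel reaction converts the primary allylic alcohol into the bromide under neutral conditions without allylic transposition or loss of olefin geometry.

Step 3
Reactants: 3 (2E,6E)-8-bromo-3,7-dimethylocta-2,6-dien-1-yl acetate
Product: 4 (2E,6E)-3,7-dimethyldeca-2,6,9-trien-1-yl acetate
Conditions: tributyl(vinyl)stannane, tris(dibenzylideneacetone)dipalladium Pd2(dba)3 (2.5 mol%), tri(2-furyl)phosphine, THF, 50 °C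
Reagents that add atoms: tributyl(vinyl)stannane, C=C[Sn](CCCC)(CCCC)CCCC
Why: In this Stille coupling zerovalent palladium inserts into the allylic C–Br bond much faster than into the allylic acetate and transfers the vinyl group to the unhindered allyl terminus with retention of the E olefin, which gives the skipped diene and the future C10.

Step 4
Reactants: 4 (2E,6E)-3,7-dimethyldeca-2,6,9-trien-1-yl acetate
Product: 5 (2E,6E)-3,7-dimethyldeca-2,6,9-trien-1-ol
Conditions: K2CO3, MeOH, 25 °C
Reagents that add atoms: none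
Why: Base-catalysed transesterification frees the allylic alcohol that directs the next step, and the skipped diene is not conjugated under these mild conditions.

Step 5
Reactants: 5 (2E,6E)-3,7-dimethyldeca-2,6,9-trien-1-ol
Product: 6 Ox-methanol
Conditions: Ti(OiPr)4 (10 mol%), D-(−)-diisopropyl tartrate (12 mol%), t-BuOOH, 4 Å molecular sieves, CH2Cl2, −20 °C
Reagents that add atoms: tert-butyl hydroperoxide, CC(C)(C)OO
Why: The Sharpless asymmetric epoxidation delivers oxygen only to the olefin of the allylic alcohol, and the D-(−)-tartrate complex selects the face that gives the (2R,3R)-epoxide, which sets C3 and C4 of the target.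

Step 6
Reactants: 6 Ox-methanol
Product: 9 ethyl 4-Ox-but-2-ynoate, via epoxy triflate 7 (not isolated), via orthoester alkyne 8 (not isolated)
Conditions: Tf2O, 2,6-lutidine, CH2Cl2, −78 °C; then LiC≡CC(OEt)3 (from 3,3,3-triethoxyprop-1-yne, n-BuLi), THF–DMPU, −78 → −30 °C; then moist silica gel, CH2Cl2, 25 °C
Reagents that add atoms: 3,3,3-triethoxyprop-1-yne, C#CC(OCC)(OCC)OCC; water, O
Why: The primary epoxy triflate 7 is displaced in an SN2 reaction by the lithium acetylide far faster than the trisubstituted epoxide is opened, the orthoester keeps the alkyne from acidifying the neighbouring CH2 during the basic step and is cleaved to the ethyl ester on moist silica, and neither stereocentre is touched.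

Step 7
Reactants: 9 ethyl 4-Ox-but-2-ynoate
Product: 11 ethyl (2Z)-2-(hydroxymethyl)-4-Ox-but-2-enoate, via vinylalane 10 (not isolated)
Conditions: i-Bu2AlH, HMPA, MeCu (10 mol%), THF, 0 °C; then CH2O (gas), −30 → 0 °C; aq. potassium sodium tartrate work-up
Reagents that add atoms: formaldehyde, C=O
Why: Conjugate hydroalumination of the ynoate by the HMPA-complexed aluminium hydride adds H and Al syn to give vinylalane 10, which is trapped at carbon by formaldehyde with retention (reductive aldol type), so the chain should end cis to the ester and a primary allylic alcohol should result without attack on the epoxide.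

Step 8
Reactants: 11 ethyl (2Z)-2-(hydroxymethyl)-4-Ox-but-2-enoate
Product: 12 ethyl (2E)-2-(bromomethyl)-4-Ox-but-2-enoate
Conditions: N-bromosuccinimide, Me2S, CH2Cl2, −20 → 0 °C
Reagents that add atoms: N-bromosuccinimide, BrN1C(=O)CCC1=O
Why: In the Corey–Kim bromination the succinimidodimethylsulfonium salt activates the primary allylic hydroxyl and bromide displaces it under neutral conditions that spare the epoxide and the olefins.

Step 9
Reactants: 13 2,2-dimethoxyacetaldehyde
Product: 14 (2R,3S)-1,1-dimethoxy-3-methylpent-4-en-2-ol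
Conditions: (Z)-but-2-ene, n-BuLi, KOt-Bu, THF, −78 → −45 °C; (+)-Ipc2BOMe, then BF3·OEt2, −78 °C; then 13, −78 °C; then NaOH, H2O2
Reagents that add atoms: (Z)-but-2-ene, C/C=C\C
Why: The Brown crotylboration runs through a closed chair transition state in which the Z-crotyl geometry fixes the 12,13-syn relation and the (+)-Ipc2B reagent derived from (−)-α-pinene selects the Re face of the aldehyde, which sets C13 as R and C12 as S.

Step 10
Reactants: 14 (2R,3S)-1,1-dimethoxy-3-methylpent-4-en-2-ol; 12 ethyl (2E)-2-(bromomethyl)-4-Ox-but-2-enoate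
Product: 18 (4S,5R)-5-[(1R,2S)-1-hydroxy-2-methylbut-3-en-1-yl]-3-methylidene-4-(Ox-methyl)oxolan-2-one, via hydroxy aldehyde 15 (not isolated), via allylindium 16 (not isolated), via hydroxy ester 17 (not isolated)
Conditions: 14, Amberlyst-15 (H+ resin), H2O, 50 °C, filter; then 12, indium powder, NaHCO3 (pH 6–7), THF–H2O (1:1), 25 °C; then 2-hydroxypyridine (cat.), toluene, 60 °C
Reagents that add atoms: water, O
Why: In this indium-mediated Barbier allylation the free α-hydroxyl and the aldehyde of 15 chelate trivalent indium so that the allyl group adds anti to the C12 branch (13,14-syn, C14 R), the allylindium 16, which equilibrates to the Z-configured σ-allyl form whatever the bromide geometry, reacts at its γ-carbon through a chair transition state (14,1-syn, C1 S), and the γ-hydroxy ester 17 closes to the cis-fused α-methylene-γ-butyrolactone.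

Step 11
Reactants: 18 (4S,5R)-5-[(1R,2S)-1-hydroxy-2-methylbut-3-en-1-yl]-3-methylidene-4-(Ox-methyl)oxolan-2-one
Product: 19 (1R,2S)-2-methyl-1-[(2R,3S)-4-methylidene-5-oxo-3-(Ox-methyl)oxolan-2-yl]but-3-en-1-yl acetate
Conditions: Ac2O, pyridine, DMAP (cat.), CH2Cl2, 0 °C
Reagents that add atoms: acetic anhydride, CC(=O)OC(C)=O
Why: DMAP-catalysed acylation of the only free hydroxyl installs the C13 acetate before macrocyclisation, which also removes the nucleophile that could later open the epoxide across the ring.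

Step 12
Reactants: 19 (1R,2S)-2-methyl-1-[(2R,3S)-4-methylidene-5-oxo-3-(Ox-methyl)oxolan-2-yl]but-3-en-1-yl acetate
Product: 20 (1S,3R,4R,7E,12S,13R,14R)-10,11-didehydroeupalmerin acetate (C10=C11 as an E/Z mixture)
Conditions: second-generation Grubbs catalyst RuCl2(=CHPh)(H2IMes)(PCy3) (10 mol%), 1,4-benzoquinone (20 mol%), toluene (1 mM), 80 °C
Reagents that add atoms: none
Why: Ring-closing olefin metathesis: the ruthenium benzylidene initiates at the unhindered C10 vinyl terminus of the skipped diene, the resulting alkylidene engages the C11 vinyl group through a metallacyclobutane, and cycloreversion expels ethylene and forms the C10=C11 bond. The closest known reaction type is the macrocyclic RCM of acyclic terminal dienes to 14-membered carbocycles and macrolides. The ring closed is the 14-membered carbocycle, in a macrocyclic mode in which both olefinic carbons become ring members. No new stereocentre is created, and the E/Z ratio at C10=C11 is irrelevant because this olefin is saturated in step 13. The step needs chemoselectivity among five C=C bonds and ring closure over oligomerisation: the trisubstituted C7=C8 olefin is inert, the electron-poor 1,1-disubstituted C15=C17 methylene is a poor partner whose intramolecular engagement would require a bridgehead olefin (with C11) or a strained 11-membered trisubstituted ring (with C10), and high dilution favours closure. The cis-fused lactone and the trans epoxide act as turn elements that bring C10 and C11 together, and benzoquinone suppresses ruthenium hydride migration of the skipped diene.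

Step 13
Reactants: 20 (1S,3R,4R,7E,12S,13R,14R)-10,11-didehydroeupalmerin acetate
Product: 22 17-(dimethylamino)-15,17-dihydroeupalmerin acetate (C15 epimer as formed), via amine adduct 21 (not isolated)
Conditions: Me2NH (2 M in THF), 0 → 25 °C, evaporate; then 2-nitrobenzenesulfonylhydrazide, Et3N, CH2Cl2, 25 °C
Reagents that add atoms: dimethylamine, CNC
Why: Aza-Michael addition of dimethylamine masks the α-methylene lactone as its Mannich base (C15 configuration is irrelevant), after which diimide generated from the sulfonylhydrazide delivers H2 in a concerted syn fashion to the disubstituted C10=C11 olefin much faster than to the trisubstituted C7=C8 olefin.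

Step 14
Reactants: 22 17-(dimethylamino)-15,17-dihydroeupalmerin acetate
Product: 24 eupalmerin acetate, via ammonium iodide 23 (not isolated)
Conditions: MeI, CH2Cl2, 25 °C; then aq. NaHCO3, EtOAc, 25 °C
Reagents that add atoms: none
Why: Exhaustive N-methylation followed by bicarbonate-induced E1cB (Hofmann-type) elimination of trimethylamine from 23 regenerates the exocyclic methylene without touching the acetate, the epoxide or the ring olefin.

**Compound list**

1 | geranyl acetate, (2E)-3,7-dimethylocta-2,6-dien-1-yl acetate | CC(C)=CCC/C(C)=C/COC(C)=O | starting material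
2 | (2E,6E)-8-hydroxy-3,7-dimethylocta-2,6-dien-1-yl acetate | OC/C(C)=C/CC/C(C)=C/COC(C)=O | intermediate
3 | (2E,6E)-8-bromo-3,7-dimethylocta-2,6-dien-1-yl acetate | BrC/C(C)=C/CC/C(C)=C/COC(C)=O | intermediate
4 | (2E,6E)-3,7-dimethyldeca-2,6,9-trien-1-yl acetate | C=CC/C(C)=C/CC/C(C)=C/COC(C)=O | intermediate
5 | (2E,6E)-3,7-dimethyldeca-2,6,9-trien-1-ol | C=CC/C(C)=C/CC/C(C)=C/CO | intermediate
6 | Ox-methanol, [(2R,3R)-3-methyl-3-[(3E)-4-methylhepta-3,6-dien-1-yl]oxiran-2-yl]methanol | C=CC/C(C)=C/CC[C@@]1(C)O[C@@H]1CO | intermediate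
7 | Ox-methyl trifluoromethanesulfonate | C=CC/C(C)=C/CC[C@@]1(C)O[C@@H]1COS(=O)(=O)C(F)(F)F | intermediate
8 | 1,1,1-triethoxy-4-Ox-but-2-yne | C=CC/C(C)=C/CC[C@@]1(C)O[C@@H]1CC#CC(OCC)(OCC)OCC | intermediate
9 | ethyl 4-Ox-but-2-ynoate | C=CC/C(C)=C/CC[C@@]1(C)O[C@@H]1CC#CC(=O)OCC | intermediate
10 | ethyl (2E)-2-(diisobutylalumanyl)-4-Ox-but-2-enoate | C=CC/C(C)=C/CC[C@@]1(C)O[C@@H]1C/C=C(/[Al](CC(C)C)CC(C)C)C(=O)OCC | intermediate
11 | ethyl (2Z)-2-(hydroxymethyl)-4-Ox-but-2-enoate | C=CC/C(C)=C/CC[C@@]1(C)O[C@@H]1C/C=C(/CO)C(=O)OCC | intermediate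
12 | ethyl (2E)-2-(bromomethyl)-4-Ox-but-2-enoate | C=CC/C(C)=C/CC[C@@]1(C)O[C@@H]1C/C=C(/CBr)C(=O)OCC | intermediate
13 | 2,2-dimethoxyacetaldehyde | COC(OC)C=O | starting material
14 | (2R,3S)-1,1-dimethoxy-3-methylpent-4-en-2-ol | COC(OC)[C@H](O)[C@@H](C)C=C | intermediate
15 | (2R,3S)-2-hydroxy-3-methylpent-4-enal | O=C[C@H](O)[C@@H](C)C=C | intermediate
16 | ethyl (2Z)-2-[(dibromoindiganyl)methyl]-4-Ox-but-2-enoate | C=CC/C(C)=C/CC[C@@]1(C)O[C@@H]1C/C=C(\C[In](Br)Br)C(=O)OCC | intermediate
17 | ethyl (3S,4R,5R,6S)-4,5-dihydroxy-6-methyl-2-methylidene-3-(Ox-methyl)oct-7-enoate | CCOC(=O)C(=C)[C@H](C[C@H]1O[C@]1(C)CC/C=C(\C)CC=C)[C@@H](O)[C@H](O)[C@@H](C)C=C | intermediate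
18 | (4S,5R)-5-[(1R,2S)-1-hydroxy-2-methylbut-3-en-1-yl]-3-methylidene-4-(Ox-methyl)oxolan-2-one | C=C1C(=O)O[C@@H]([C@H](O)[C@@H](C)C=C)[C@H]1C[C@H]1O[C@]1(C)CC/C=C(\C)CC=C | intermediate
19 | (1R,2S)-2-methyl-1-[(2R,3S)-4-methylidene-5-oxo-3-(Ox-methyl)oxolan-2-yl]but-3-en-1-yl acetate | C=C1C(=O)O[C@@H]([C@H](OC(C)=O)[C@@H](C)C=C)[C@H]1C[C@H]1O[C@]1(C)CC/C=C(\C)CC=C | intermediate
20 | (1S,3R,4R,7E,12S,13R,14R)-10,11-didehydroeupalmerin acetate, C10=C11 E/Z mixture | C=C1C(=O)O[C@H]2[C@H](OC(C)=O)[C@@H](C)C=CC/C(C)=C/CC[C@@]3(C)O[C@@H]3C[C@@H]12 | intermediate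
21 | 17-(dimethylamino)-15,17-dihydro derivative of 20, C15 undefined | CN(C)CC1C(=O)O[C@H]2[C@H](OC(C)=O)[C@@H](C)C=CC/C(C)=C/CC[C@@]3(C)O[C@@H]3C[C@@H]12 | intermediate
22 | 17-(dimethylamino)-15,17-dihydroeupalmerin acetate, C15 undefined | CN(C)CC1C(=O)O[C@H]2[C@H](OC(C)=O)[C@@H](C)CCC/C(C)=C/CC[C@@]3(C)O[C@@H]3C[C@@H]12 | intermediate
23 | N,N,N-trimethylammonium iodide of 22 | C[N+](C)(C)CC1C(=O)O[C@H]2[C@H](OC(C)=O)[C@@H](C)CCC/C(C)=C/CC[C@@]3(C)O[C@@H]3C[C@@H]12.[I-] | intermediate
24 | eupalmerin acetate, (1S,3R,4R,7E,12S,13R,14R) | C=C1C(=O)O[C@H]2[C@H](OC(C)=O)[C@@H](C)CCC/C(C)=C/CC[C@@]3(C)O[C@@H]3C[C@@H]12 | target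

**Step count and risks**

Total step count: 14. Longest linear sequence: 13 steps (steps 1–8 and 10–14); step 9 makes the second fragment.

Steps most likely to fail:

1. Step 10. The trisubstituted epoxide may be opened by acid or by trivalent indium in water, including cyclisation of the new C14 hydroxyl onto C3, and chelation control may erode so that facial mixtures form. The fallback sets out from 14 and returns at 18; it moves the union to an anhydrous, ether-chelated zinc manifold. Alcohol 14 is converted with NaH and 4-methoxybenzyl chloride into the PMB ether 1-({[(2R,3S)-1,1-dimethoxy-3-methylpent-4-en-2-yl]oxy}methyl)-4-methoxybenzene F1. The acetal is hydrolysed (aq. HCl, THF, 40 °C) to (2R,3S)-2-[(4-methoxybenzyl)oxy]-3-methylpent-4-enal F2. F2 and bromide 12 are added to activated zinc in dry THF (Dreiding–Schmidt reaction); the ether and the aldehyde chelate divalent zinc, the zinc alkoxide lactonises in the flask, and the PMB-protected lactone F3 should result. DDQ in CH2Cl2–pH 7 buffer then releases 18.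

2. Step 7. The aluminium hydride may attack the epoxide or reduce the ester, and capture of the vinylalane by formaldehyde may be incomplete. The fallback sets out from 9 and returns at 11. Syn-hydrostannation of 9 with Bu3SnH and Pd(PPh3)4 should give ethyl (2E)-4-Ox-2-(tributylstannyl)but-2-enoate F4. Iodine converts F4 with retention into ethyl (2E)-2-iodo-4-Ox-but-2-enoate F5. Stille coupling of F5 with (tributylstannyl)methanol (Pd(PPh3)4, dioxane, 80 °C) then delivers 11.

3. Step 12. Intermolecular metathesis may outrun closure at the branched C11 olefin, and ruthenium hydride migration may conjugate the skipped diene. The fallback sets out from 11 and returns at 24. It still forms C10=C11 by ring closure, but in a temporary silicon-tethered ring, and leaves the carbocycle to a macro-Barbier reaction.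
   - The crotylboration of step 9 applied to 2-[(4-methoxybenzyl)oxy]acetaldehyde gives (2R,3S)-1-[(4-methoxybenzyl)oxy]-3-methylpent-4-en-2-ol F6.
   - F6 and 11 are joined with i-Pr2SiCl2 and imidazole as the diisopropylsilylene bis-ether F7.
   - The catalyst of step 12 closes the 18-membered silaketal ring through C10=C11 to give F8; the trisubstituted enoate is inert.
   - Diimide (2-nitrobenzenesulfonylhydrazide, Et3N) gives the 10,11-saturated ring F9.
   - Bu4NF removes the tether to give the diol F10.
   - N-bromosuccinimide/Me2S converts the allylic alcohol into the bromide F11.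
   - DDQ gives the bromo diol F12.
   - TEMPO/PhI(OAc)2 oxidises the primary alcohol to the α-hydroxy aldehyde F13.
   - Indium in buffered THF–H2O at high dilution closes the carbocycle and the lactone to give 13-O-deacetyleupalmerin acetate F14.
   - Ac2O/pyridine then gives 24.

Further compounds
F1 | step 10 | 1-({[(2R,3S)-1,1-dimethoxy-3-methylpent-4-en-2-yl]oxy}methyl)-4-methoxybenzene | COC(OC)[C@H](OCc1ccc(OC)cc1)[C@@H](C)C=C
F2 | step 10 | (2R,3S)-2-[(4-methoxybenzyl)oxy]-3-methylpent-4-enal | O=C[C@H](OCc1ccc(OC)cc1)[C@@H](C)C=C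
F3 | step 10 | 13-O-(4-methoxybenzyl) ether of lactone 18 | C=C1C(=O)O[C@@H]([C@H](OCc2ccc(OC)cc2)[C@@H](C)C=C)[C@H]1C[C@H]1O[C@]1(C)CC/C=C(\C)CC=C
F4 | step 7 | ethyl (2E)-4-Ox-2-(tributylstannyl)but-2-enoate | C=CC/C(C)=C/CC[C@@]1(C)O[C@@H]1C/C=C(/[Sn](CCCC)(CCCC)CCCC)C(=O)OCC
F5 | step 7 | ethyl (2E)-2-iodo-4-Ox-but-2-enoate | C=CC/C(C)=C/CC[C@@]1(C)O[C@@H]1C/C=C(/I)C(=O)OCC
F6 | step 12 | (2R,3S)-1-[(4-methoxybenzyl)oxy]-3-methylpent-4-en-2-ol | COc1ccc(COC[C@H](O)[C@@H](C)C=C)cc1
F7 | step 12 | diisopropylsilylene bis-ether of 11 (primary O) and F6 (secondary O) | C=CC/C(C)=C/CC[C@@]1(C)O[C@@H]1C/C=C(/CO[Si](C(C)C)(C(C)C)O[C@@H](COCc1ccc(OC)cc1)[C@@H](C)C=C)C(=O)OCC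
F8 | step 12 | 18-membered silaketal macrocycle with C10=C11 (E/Z mixture) | CCOC(=O)/C1=C\C[C@H]2O[C@]2(C)CC/C=C(\C)CC=C[C@H](C)[C@H](COCc2ccc(OC)cc2)O[Si](C(C)C)(C(C)C)OC1
F9 | step 12 | 10,11-dihydro derivative of F8 | CCOC(=O)/C1=C\C[C@H]2O[C@]2(C)CC/C=C(\C)CCC[C@H](C)[C@H](COCc2ccc(OC)cc2)O[Si](C(C)C)(C(C)C)OC1
F10 | step 12 | seco diol: ethyl (2Z)-2-(hydroxymethyl) enoate with free C13 hydroxyl and C14 PMB ether | CCOC(=O)/C(CO)=C\C[C@H]1O[C@]1(C)CC/C=C(\C)CCC[C@H](C)[C@@H](O)COCc1ccc(OC)cc1
F11 | step 12 | allylic bromide of F10 | CCOC(=O)/C(CBr)=C\C[C@H]1O[C@]1(C)CC/C=C(\C)CCC[C@H](C)[C@@H](O)COCc1ccc(OC)cc1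
F12 | step 12 | bromo 13,14-diol from F11 | CCOC(=O)/C(CBr)=C\C[C@H]1O[C@]1(C)CC/C=C(\C)CCC[C@H](C)[C@@H](O)CO
F13 | step 12 | bromo α-hydroxy aldehyde from F12 | CCOC(=O)/C(CBr)=C\C[C@H]1O[C@]1(C)CC/C=C(\C)CCC[C@H](C)[C@@H](O)C=O
F14 | step 12 | 13-O-deacetyleupalmerin acetate (13-hydroxy macrocyclic lactone) | C=C1C(=O)O[C@H]2[C@H](O)[C@@H](C)CCC/C(C)=C/CC[C@@]3(C)O[C@@H]3C[C@@H]12
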